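Violet receives more L than grey, 3.60 equiv against 1.20 equiv, and the two flasks agree in every other charge and in the time. Z is the substrate, X the catalyst, E the species formed on the way, L the reagent and G the product.

all flasks: Z 2.0 mM; X 5 mol%; time 2.5 min

| flask | L |
|---|---|
| grey | 1.20 equiv |
| violet | 3.60 equiv |

    Z + X → X + E (k1 = 310 L mol⁻¹ s⁻¹)
    L + X + E ⇌ X + G (K2 = 390 L mol⁻¹, k2 = 81000 L² mol⁻² s⁻¹)

- which of these there is most of at the end, counted by the Z in it, grey (E / Z / G)
- which of these there is most of at the end, counted by the Z in it, violet (E / Z / G)
- the largest of these amounts at the end, in percent of the Z charged, grey
- the largest of these amounts at the end, in percent of the Z charged, violet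

Take step 1 first. X is not consumed, so Z decays in a pseudo-first-order way at k1[X], with a half-life of 0.373 min. L does not enter this step, so both flasks keep 0.956% of their Z at the end, and nearly all of the charged Z has moved on.

Now add the forward half of step 2 and follow one molecule of E in grey: it hops to G at k2[X][L], which is 0.0194 s⁻¹ at the charged L. With the back half added, G hops to E at (k2/K2)[X], which is 0.0208 s⁻¹. X multiplies both hops and drops out of their ratio, which is 0.936 in grey. This ratio is O, the odds of G over E, equal to K2 times the free L. The hops together give a half-life of 0.287 min, shorter than 2.5 min, so the molecule should end close to its odds.

These odds would put 48.3% in G. The last addition is that each G formed takes one L from solution, which lowers O. Requiring G/E to equal K2 times the L remaining gives a quadratic, and its root is a G share of 38.8% in grey and 69.4% in violet. After trimming for the remaining Z, my reckoning is E at 60.6% in grey and G at 68.7% in violet.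

The forecast gives E at 61% in grey and G at 68.5% in violet, holding that “excess L flips the main species from E to G”.

The flasks give E at 61.2% in grey and G at 68.3% in violet, with Z at 0.956% in each. In grey, the relaxation half-life of step 2 alone at the end, both ways together, 0.263 min, is shorter than 2.5 min, and G/E stands at 0.619 against an O of 0.641 from the L left. A neighbour, the same flask as grey but with 2.00 equiv of L, has an O of 1.15 from its L left, above 1, and it ends with G at 52.3% against E at 46.7%.

The constants used here are those of an exercise; no experiment stands behind them.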